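The enone ring (C1–C2–C3) is opened by a retro-olefination and the bond C4–C11 is added back, because the cyclobutane C4–C5–C11–C10, whose 1,3-carbons C5 and C10 are spanned by the C6–C9 chain of the seven-membered ring, is the hydrogenolysis product of a bridged bicyclobutane. The key step decomposes a diazoester at C4, held on quaternary C10, and adds the carbenoid across the ring olefin C11=C5: one operation makes C4–C5 and C4–C11, closes both three-membered rings and sets C4, C5 and C11 from C10. Its precursor is a silyl-protected cyclohept-2-enyl diazoacetate carrying C1 as a silyloxymethyl group on C11.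

Key step: step 16

Numbering used throughout: C1 ketone carbon; C2=C3 olefin, C3 bearing CH3; C4 (on C3) and C11 (on C1) the cyclobutane CH atoms; C5 cyclobutane CH; C6 C(CH3)2; C7 CH–O (3-methylbutanoate); C8 CH2; C9 CH–O (tiglate); C10 C–CH3. The target is 4R,5S,7R,9R,10R,11R in this numbering.

Remarks on the design
- O7 carries a triisopropylsilyl group through the key step. A 4-methoxybenzyl ether there would be cleaved by H2 over Pd in the next step. Its ether oxygen (same ring face as the carbenoid) and its benzylic C–H bonds would also open ylide and insertion channels.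
- The diazo group is introduced by detrifluoroacetylative transfer, because the CH2 of a simple ester is not acidic enough for direct transfer from a sulfonyl azide.
- The seven-membered ring is closed between C10 and C11 by a Dieckmann condensation and C11=C5 is generated inside the ring. No ring closure has to join two olefins that both sit on quaternary carbons.
- Assumption: the hydrogenolysis product is drawn as the syn, exo-face adduct (carbon substituents at C4 and C11 both on the side of the C6–C9 bridge). Other C4/C11 epimers would serve equally, since both centres are equilibrated in step 22.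
- Assumption: methyl glyoxylate (cracked before use) and dimethyl (diazomethyl)phosphonate are bought.

Step 1
Reactants: 1 3-methylbutan-2-one; 2 methyl acrylate
Product: 3 methyl 4,4-dimethyl-5-oxohexanoate
Conditions: t-BuOK (0.1 equiv), t-BuOH, 0 °C to rt
Reagents that add atoms: none
Why: Base-catalysed Michael addition through the more substituted enolate of 1 alkylates the methine carbon and creates quaternary C6 with its two methyl groups, and a catalytic amount of base at low temperature should stop before Claisen cyclisation of the product.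

Step 2
Reactants: 3 methyl 4,4-dimethyl-5-oxohexanoate
Product: 4 methyl 4,4-dimethyl-5-(trimethylsilyloxy)hex-5-enoate
Conditions: Me3SiOTf, Et3N, CH2Cl2, 0 °C
Reagents that add atoms: trimethylsilyl triflate, C[Si](C)(C)OS(=O)(=O)C(F)(F)F
Why: Soft enolisation silylates only the ketone, and because C6 is quaternary the silyl enol ether can form only toward the methyl group that becomes C8.

Step 3
Reactants: 4 methyl 4,4-dimethyl-5-(trimethylsilyloxy)hex-5-enoate; 5 methyl glyoxylate
Product: 7 dimethyl (2R)-2-hydroxy-5,5-dimethyl-4-oxooctanedioate, via trimethylsilyl ether 6 (not isolated)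
Conditions: Cu(OTf)2 (10 mol %), (R,R)-t-Bu-box [2,2'-(propane-2,2-diyl)bis((4R)-4-tert-butyl-4,5-dihydrooxazole), 11 mol %], THF, −78 °C; then 1 M HCl, THF, 0 °C
Reagents that add atoms: none
Why: Catalytic asymmetric Mukaiyama aldol addition in which methyl glyoxylate is bound as a five-membered chelate on the copper bis(oxazoline) complex, whose tert-butyl groups shield one aldehyde face, and the (R,R)-ligand is chosen because it should deliver the (R)-carbinol at C9 (mirror image of the usual (S,S)-ligand/(S)-product pairing).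

Step 4
Reactants: 7 dimethyl (2R)-2-hydroxy-5,5-dimethyl-4-oxooctanedioate
Product: 8 dimethyl (2R,4R)-2,4-dihydroxy-5,5-dimethyloctanedioate
Conditions: Me4NBH(OAc)3, MeCN/AcOH (1:1), −30 °C; used crude
Reagents that add atoms: none
Why: Evans–Saksena reduction, in which the C9 hydroxyl binds boron and delivers hydride intramolecularly through a chair-like transition state, should give the 1,3-anti diol and so set C7 as (R).

Step 5
Reactants: 8 dimethyl (2R,4R)-2,4-dihydroxy-5,5-dimethyloctanedioate
Product: 9 dimethyl (2R,4R)-2-(tert-butyldimethylsilyloxy)-4-hydroxy-5,5-dimethyloctanedioate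
Conditions: t-BuMe2SiCl, imidazole, DMF, 0 °C
Reagents that add atoms: tert-butyldimethylsilyl chloride, CC(C)(C)[Si](C)(C)Cl
Why: Silyl chloride with imidazole discriminates on steric grounds between the open C9 hydroxyl next to the ester and the neopentylic C7 hydroxyl beside quaternary C6.

Step 6
Reactants: 9 dimethyl (2R,4R)-2-(tert-butyldimethylsilyloxy)-4-hydroxy-5,5-dimethyloctanedioate
Product: 10 dimethyl (2R,4R)-2-(tert-butyldimethylsilyloxy)-5,5-dimethyl-4-(triisopropylsilyloxy)octanedioate
Conditions: i-Pr3SiOTf, 2,6-lutidine, CH2Cl2, 0 °C to rt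
Reagents that add atoms: triisopropylsilyl triflate, CC(C)[Si](C(C)C)(C(C)C)OS(=O)(=O)C(F)(F)F
Why: The more reactive silyl triflate silylates the hindered C7 hydroxyl, and the triisopropylsilyl ether is chosen because it outlasts the two tert-butyldimethylsilyl ethers later and is inert toward a carbenoid and toward H2 over Pd.

Step 7
Reactants: 10 dimethyl (2R,4R)-2-(tert-butyldimethylsilyloxy)-5,5-dimethyl-4-(triisopropylsilyloxy)octanedioate
Product: 11 methyl (3R,5R)-3-(tert-butyldimethylsilyloxy)-6,6-dimethyl-2-oxo-5-(triisopropylsilyloxy)cycloheptane-1-carboxylate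
Conditions: LiN(SiMe3)2 (2.2 equiv), THF (0.02 M), −78 to 0 °C; AcOH quench
Reagents that add atoms: none
Why: Dieckmann condensation in which the kinetic enolate forms at unhindered C11 and attacks the C10 ester to close the seven-membered ring (7-exo-trig), while the alternative closure from C9 onto the C1 ester is reversible because its product has no acidic α-hydrogen, and the product stays as its enolate, which protects C9 from epimerisation.

Step 8
Reactants: 11 methyl (3R,5R)-3-(tert-butyldimethylsilyloxy)-6,6-dimethyl-2-oxo-5-(triisopropylsilyloxy)cycloheptane-1-carboxylate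
Product: 12 methyl (3R,5R)-3-(tert-butyldimethylsilyloxy)-6,6-dimethyl-2-(trifluoromethanesulfonyloxy)-5-(triisopropylsilyloxy)cyclohept-1-ene-1-carboxylate
Conditions: Tf2O, i-Pr2NEt, CH2Cl2, −78 °C
Reagents that add atoms: triflic anhydride, O=S(=O)(OS(=O)(=O)C(F)(F)F)C(F)(F)F
Why: O-Triflation of the β-keto ester enol fixes the C10=C11 double bond inside the ring as an enol triflate ready for cross-coupling.

Step 9
Reactants: 12 enol triflate
Product: 13 methyl (3R,5R)-3-(tert-butyldimethylsilyloxy)-2,6,6-trimethyl-5-(triisopropylsilyloxy)cyclohept-1-ene-1-carboxylate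
Conditions: MeMgBr (1.5 equiv), Fe(acac)3 (5 mol %), THF/NMP, −30 °C
Reagents that add atoms: methylmagnesium bromide, C[Mg]Br
Why: Iron-catalysed Kumada-type cross-coupling of the electron-poor enol triflate with the methyl Grignard reagent is much faster than addition to the ester at this temperature and puts the methyl group on C10.

Step 10
Reactants: 13 methyl (3R,5R)-3-(tert-butyldimethylsilyloxy)-2,6,6-trimethyl-5-(triisopropylsilyloxy)cyclohept-1-ene-1-carboxylate
Product: 14 [(3R,5R)-3-(tert-butyldimethylsilyloxy)-2,6,6-trimethyl-5-(triisopropylsilyloxy)cyclohept-1-en-1-yl]methanol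
Conditions: i-Bu2AlH (3 equiv), CH2Cl2, −78 to 0 °C; Rochelle salt work-up
Reagents that add atoms: none
Why: Hydride reduction of the conjugated ester gives the allylic alcohol that carries C1 and leaves the silyl ethers untouched.

Step 11
Reactants: 14 allylic alcohol
Product: 16 methyl 2-[(1R,5R,7R)-7-(tert-butyldimethylsilyloxy)-1,4,4-trimethyl-2-methylidene-5-(triisopropylsilyloxy)cycloheptyl]acetate, via ketene acetal 15 (not isolated)
Conditions: MeC(OMe)3 (10 equiv), EtCO2H (0.1 equiv), xylene, 140 °C, MeOH distilled off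
Reagents that add atoms: trimethyl orthoacetate, CC(OC)(OC)OC
Why: Johnson–Claisen rearrangement in which the ketene acetal formed on O1 undergoes a [3,3] shift that makes C4–C10 and the quaternary stereocentre C10 and moves the olefin to C11=C1, and A(1,2) strain with the C10 methyl group holds the C9 silyloxy group pseudo-axial, so the new bond should form on the opposite ring face and place the acetate arm trans to O9.

Step 12
Reactants: 16 methylidene ester
Product: 17 methyl 2-[(4S,5R,7R)-5-(tert-butyldimethylsilyloxy)-4,8,8-trimethyl-7-(triisopropylsilyloxy)-1-oxaspiro[2.6]nonan-4-yl]acetate (either configuration at the spiro carbon)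
Conditions: mCPBA, NaHCO3, CH2Cl2, 0 °C
Reagents that add atoms: 3-chloroperoxybenzoic acid, OOC(=O)c1cccc(Cl)c1
Why: Prilezhaev epoxidation of the only olefin, where the configuration of the new spiro carbon is of no consequence because it becomes sp2 again in the next step.

Step 13
Reactants: 17 spiro-epoxide
Product: 18 methyl 2-[(1R,5R,7R)-7-(tert-butyldimethylsilyloxy)-2-(hydroxymethyl)-1,4,4-trimethyl-5-(triisopropylsilyloxy)cyclohept-2-en-1-yl]acetate
Conditions: Cp2TiCl2 (2.5 equiv), Mn dust, THF, rt; then 0.5 M HCl (brief)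
Reagents that add atoms: none
Why: Cp2TiCl (trivalent titanium, formed in the flask) opens the epoxide homolytically to the tertiary C11 radical, and loss of a β-hydrogen to a second titanium centre can occur only at C5 because C10 is quaternary, so the epoxide should isomerise to the primary allylic alcohol with the C11=C5 ring olefin.

Step 14
Reactants: 18 allylic alcohol
Product: 19 methyl 2-[(1R,5R,7R)-7-(tert-butyldimethylsilyloxy)-2-[(tert-butyldimethylsilyloxy)methyl]-1,4,4-trimethyl-5-(triisopropylsilyloxy)cyclohept-2-en-1-yl]acetate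
Conditions: t-BuMe2SiCl, imidazole, CH2Cl2, rt
Reagents that add atoms: tert-butyldimethylsilyl chloride, CC(C)(C)[Si](C)(C)Cl
Why: Routine silylation of the primary allylic alcohol, with a bulky silyl ether kept on O1 because it is a poor ylide donor toward the carbenoid of step 16.

Step 15
Reactants: 19 trisilylated ester
Product: 21 methyl 2-diazo-2-[(1S,5R,7R)-7-(tert-butyldimethylsilyloxy)-2-[(tert-butyldimethylsilyloxy)methyl]-1,4,4-trimethyl-5-(triisopropylsilyloxy)cyclohept-2-en-1-yl]acetate, via trifluoroacetyl ester 20 (not isolated)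
Conditions: LiN(i-Pr)2, THF, −78 °C; CF3CO2CH2CF3, −78 °C; aq. NH4Cl; then 4-acetamidobenzenesulfonyl azide, Et3N, H2O (1 equiv), MeCN, rt
Reagents that add atoms: 4-acetamidobenzenesulfonyl azide, CC(=O)Nc1ccc(cc1)S(=O)(=O)N=[N+]=[N-]
Why: Detrifluoroacetylative (Regitz-type) diazo transfer in which Claisen trifluoroacetylation of the ester enolate makes C4 acidic enough to accept the diazo group from the sulfonyl azide, after which the trifluoroacetyl group leaves on nitrogen as the sulfonamide.

Step 16
Reactants: 21 diazoester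
Product: 22 methyl 3-(tert-butyldimethylsilyloxy)-1-[(tert-butyldimethylsilyloxy)methyl]-2,6,6-trimethyl-5-(triisopropylsilyloxy)tricyclo[5.1.0.0(2,8)]octane-8-carboxylate (central bond C4–C11; C6–C9 bridge endo; H-5 and the C10 methyl exo)
Conditions: Rh2(OAc)4 (1 mol %), CH2Cl2, 0 °C to rt, 21 added over 4 h
Reagents that add atoms: none
Why: Proposed new method: Rh2(OAc)4 should take N2 from 21 to give an electrophilic rhodium carbenoid at C4, which adds in a concerted but asynchronous [2+1] fashion to the C11=C5 olefin one atom away, the C4–C5 bond to the less substituted terminus leading while positive charge builds at tertiary C11 and then collapses to C4–C11. The closest known reaction type is the dirhodium-catalysed intramolecular cyclopropanation of 2-diazopent-4-enoates to bicyclo[1.1.0]butane-1-carboxylates, which has not been run on a trisubstituted olefin inside a seven-membered ring. Ring C4–C11–C5 is closed by this carbene [2+1] addition, and ring C4–C10–C11 is closed by the same C4–C11 bond as a 3-exo-trig closure of the one-atom tether through C10. The three new stereocentres C4, C5 and C11 are all controlled by C10, since the tether allows addition only to the olefin face that carries the C4 arm, which puts the C6–C9 bridge endo and leaves H-5 and the C10 methyl group exo. The step needs chemoselectivity for the olefin over hydride shift, C–H insertion, ylide formation and carbene dimerisation: C10 has no hydrogen to shift, the only activated 1,5-C–H bond (H-7) points to the opposite ring face, the oxygens carry bulky silyl groups that are poor ylide donors, and slow addition keeps the diazoester dilute.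

Step 17
Reactants: 22 bicyclobutane ester
Product: 23 methyl 2-(tert-butyldimethylsilyloxy)-8-[(tert-butyldimethylsilyloxy)methyl]-1,5,5-trimethyl-4-(triisopropylsilyloxy)bicyclo[4.1.1]octane-7-carboxylate (H-4 and H-11 on the face away from the C6–C9 bridge)
Conditions: H2 (1 atm), 5% Pd/C, EtOAc, rt
Reagents that add atoms: none
Why: Catalytic hydrogenolysis of a bicyclobutane, in which the central C4–C11 bond is the weakest bond of the cage and is conjugated with the ester, so it should be cleaved first to give the cyclobutane with hydrogen delivered to the open exo face, while the configuration at C4 and C11 is not critical and silyl ethers are stable under these conditions.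

Step 18
Reactants: 23 cyclobutane ester
Product: 24 methyl enol ether of the C3 ketone, tert-butyl{[2-(tert-butyldimethylsilyloxy)-7-(1-methoxyethenyl)-1,5,5-trimethyl-4-(triisopropylsilyloxy)bicyclo[4.1.1]octan-8-yl]methoxy}dimethylsilane
Conditions: Cp2Ti(μ-Cl)(μ-CH2)AlMe2 (Tebbe reagent), pyridine (cat.), THF/toluene, −40 °C to rt
Reagents that add atoms: Tebbe reagent, C[Al](C)Cl.C=[Ti](C1C=CC=C1)C1C=CC=C1
Why: Tebbe methylenation converts even hindered esters into methyl enol ethers under non-basic conditions and so masks the C3 methyl ketone without touching the silyl ethers or the α-stereocentre.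

Step 19
Reactants: 24 methyl enol ether
Product: 26 1-[2-(tert-butyldimethylsilyloxy)-8-(hydroxymethyl)-1,5,5-trimethyl-4-(triisopropylsilyloxy)bicyclo[4.1.1]octan-7-yl]ethan-1-one, via silyl ketone 25 (not isolated)
Conditions: 1 M HCl/THF (1:4), 0 °C to rt
Reagents that add atoms: water, O
Why: Aqueous acid hydrolyses the enol ether to the C3 methyl ketone at once and then cleaves the primary silyl ether on O1, which reacts far faster than the hindered secondary silyl ethers on O9 and O7.

Step 20
Reactants: 26 hydroxy ketone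
Product: 27 8-acetyl-2-(tert-butyldimethylsilyloxy)-1,5,5-trimethyl-4-(triisopropylsilyloxy)bicyclo[4.1.1]octane-7-carbaldehyde
Conditions: Dess–Martin periodinane, NaHCO3, CH2Cl2, rt
Reagents that add atoms: none
Why: Dess–Martin oxidation under buffered, non-basic conditions gives the aldehyde at C1 without enolising the neighbouring centres.

Step 21
Reactants: 27 keto aldehyde
Product: 28 dimethyl {2-[8-acetyl-2-(tert-butyldimethylsilyloxy)-1,5,5-trimethyl-4-(triisopropylsilyloxy)bicyclo[4.1.1]octan-7-yl]-2-oxoethyl}phosphonate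
Conditions: (MeO)2P(O)CHN2, SnCl2 (20 mol %), CH2Cl2, rt
Reagents that add atoms: dimethyl (diazomethyl)phosphonate, COP(=O)(OC)C=[N+]=[N-]
Why: Roskamp-type homologation in which the diazo carbon adds to the SnCl2-activated aldehyde and a 1,2-hydride shift with loss of N2 gives the β-keto phosphonate and brings in C2, while ketones do not react under these conditions, so the C3 methyl ketone is untouched and no base is present that could start an aldol reaction.

Step 22
Reactants: 28 keto phosphonate
Product: 29 (1R,2R,3R,5R,7S,8R)-3-(tert-butyldimethylsilyloxy)-2,6,6,11-tetramethyl-5-(triisopropylsilyloxy)tricyclo[5.4.0.0(2,8)]undec-10-en-9-one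
Conditions: K2CO3, 18-crown-6, toluene, 80 °C
Reagents that add atoms: none
Why: Intramolecular Horner–Wadsworth–Emmons olefination (6-exo-trig attack of C2 on the C3 ketone) closes the enone ring, C4 and C11 are both α to carbonyl groups and should interconvert by enolisation under carbonate, only the isomer with both carbonyl arms axial on the face opposite the C6–C9 bridge can cyclise (Curtin–Hammett), and after closure both centres are bridgeheads that can no longer epimerise.

Step 23
Reactants: 29 bis-silyl enone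
Product: 30 (1R,2R,3R,5R,7S,8R)-3-hydroxy-2,6,6,11-tetramethyl-5-(triisopropylsilyloxy)tricyclo[5.4.0.0(2,8)]undec-10-en-9-one
Conditions: HF·pyridine, pyridine, THF, 0 °C to rt
Reagents that add atoms: none
Why: Acidic fluoride cleaves a tert-butyldimethylsilyl ether much faster than a triisopropylsilyl ether, which frees O9 alone.

Step 24
Reactants: 30 C9 alcohol
Product: 31 (1R,2R,3R,5R,7S,8R)-2,6,6,11-tetramethyl-9-oxo-5-(triisopropylsilyloxy)tricyclo[5.4.0.0(2,8)]undec-10-en-3-yl (2E)-2-methylbut-2-enoate
Conditions: (E)-2-methylbut-2-enoyl chloride, DMAP, pyridine, CH2Cl2, 40 °C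
Reagents that add atoms: (E)-2-methylbut-2-enoyl chloride (tigloyl chloride), C/C=C(\C)C(Cl)=O
Why: Acyl-pyridinium (DMAP-catalysed) acylation of the hindered secondary alcohol, in which the (E)-2-methylbut-2-enoyl group is the thermodynamically stable isomer and should not isomerise.

Step 25
Reactants: 31 C9 tiglate
Product: 32 (1R,2R,3R,5R,7S,8R)-5-hydroxy-2,6,6,11-tetramethyl-9-oxotricyclo[5.4.0.0(2,8)]undec-10-en-3-yl (2E)-2-methylbut-2-enoate
Conditions: HF·pyridine (excess), THF, rt to 40 °C
Reagents that add atoms: none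
Why: Prolonged treatment with excess acidic fluoride removes the triisopropylsilyl ether, and the acidic medium avoids migration of the O9 ester to O7.

Step 26
Reactants: 32 C7 alcohol
Product: 33 CNP0194415.1, (1R,2R,3R,5R,7S,8R)-2,6,6,11-tetramethyl-5-(3-methylbutanoyloxy)-9-oxotricyclo[5.4.0.0(2,8)]undec-10-en-3-yl (2E)-2-methylbut-2-enoate
Conditions: 3-methylbutanoyl chloride, DMAP, pyridine, CH2Cl2, rt
Reagents that add atoms: 3-methylbutanoyl chloride, CC(C)CC(Cl)=O
Why: Acylation of the C7 hydroxyl with the acid chloride completes the target, all six stereocentres being in place.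

Compound list
1 | 3-methylbutan-2-one | CC(=O)C(C)C | starting material
2 | methyl acrylate | C=CC(=O)OC | starting material
3 | methyl 4,4-dimethyl-5-oxohexanoate | COC(=O)CCC(C)(C)C(C)=O | intermediate
4 | methyl 4,4-dimethyl-5-(trimethylsilyloxy)hex-5-enoate | COC(=O)CCC(C)(C)C(=C)O[Si](C)(C)C | intermediate
5 | methyl glyoxylate (methyl 2-oxoacetate) | COC(=O)C=O | starting material
6 | dimethyl (2R)-5,5-dimethyl-4-oxo-2-(trimethylsilyloxy)octanedioate | COC(=O)CCC(C)(C)C(=O)C[C@@H](O[Si](C)(C)C)C(=O)OC | intermediate (not isolated)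
7 | dimethyl (2R)-2-hydroxy-5,5-dimethyl-4-oxooctanedioate | COC(=O)CCC(C)(C)C(=O)C[C@@H](O)C(=O)OC | intermediate
8 | dimethyl (2R,4R)-2,4-dihydroxy-5,5-dimethyloctanedioate (anti diol) | COC(=O)CCC(C)(C)[C@H](O)C[C@@H](O)C(=O)OC | intermediate
9 | dimethyl (2R,4R)-2-(tert-butyldimethylsilyloxy)-4-hydroxy-5,5-dimethyloctanedioate | COC(=O)CCC(C)(C)[C@H](O)C[C@@H](O[Si](C)(C)C(C)(C)C)C(=O)OC | intermediate
10 | dimethyl (2R,4R)-2-(tert-butyldimethylsilyloxy)-5,5-dimethyl-4-(triisopropylsilyloxy)octanedioate | COC(=O)CCC(C)(C)[C@H](O[Si](C(C)C)(C(C)C)C(C)C)C[C@@H](O[Si](C)(C)C(C)(C)C)C(=O)OC | intermediate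
11 | methyl (3R,5R)-3-(tert-butyldimethylsilyloxy)-6,6-dimethyl-2-oxo-5-(triisopropylsilyloxy)cycloheptane-1-carboxylate (C1 epimers and enol) | COC(=O)C1CC(C)(C)[C@H](O[Si](C(C)C)(C(C)C)C(C)C)C[C@@H](O[Si](C)(C)C(C)(C)C)C1=O | intermediate
12 | methyl (3R,5R)-3-(tert-butyldimethylsilyloxy)-6,6-dimethyl-2-(trifluoromethanesulfonyloxy)-5-(triisopropylsilyloxy)cyclohept-1-ene-1-carboxylate | COC(=O)C1=C(OS(=O)(=O)C(F)(F)F)[C@H](O[Si](C)(C)C(C)(C)C)C[C@@H](O[Si](C(C)C)(C(C)C)C(C)C)C(C)(C)C1 | intermediate
13 | methyl (3R,5R)-3-(tert-butyldimethylsilyloxy)-2,6,6-trimethyl-5-(triisopropylsilyloxy)cyclohept-1-ene-1-carboxylate | COC(=O)C1=C(C)[C@H](O[Si](C)(C)C(C)(C)C)C[C@@H](O[Si](C(C)C)(C(C)C)C(C)C)C(C)(C)C1 | intermediate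
14 | [(3R,5R)-3-(tert-butyldimethylsilyloxy)-2,6,6-trimethyl-5-(triisopropylsilyloxy)cyclohept-1-en-1-yl]methanol | OCC1=C(C)[C@H](O[Si](C)(C)C(C)(C)C)C[C@@H](O[Si](C(C)C)(C(C)C)C(C)C)C(C)(C)C1 | intermediate
15 | 1-methoxyethenyl ether of 14 (mixed ketene acetal) | COC(=C)OCC1=C(C)[C@H](O[Si](C)(C)C(C)(C)C)C[C@@H](O[Si](C(C)C)(C(C)C)C(C)C)C(C)(C)C1 | intermediate (not isolated)
16 | methyl 2-[(1R,5R,7R)-7-(tert-butyldimethylsilyloxy)-1,4,4-trimethyl-2-methylidene-5-(triisopropylsilyloxy)cycloheptyl]acetate | COC(=O)C[C@]1(C)C(=C)CC(C)(C)[C@H](O[Si](C(C)C)(C(C)C)C(C)C)C[C@H]1O[Si](C)(C)C(C)(C)C | intermediate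
17 | methyl 2-[(4S,5R,7R)-5-(tert-butyldimethylsilyloxy)-4,8,8-trimethyl-7-(triisopropylsilyloxy)-1-oxaspiro[2.6]nonan-4-yl]acetate (spiro carbon: either configuration) | COC(=O)C[C@]1(C)C2(CO2)CC(C)(C)[C@H](O[Si](C(C)C)(C(C)C)C(C)C)C[C@H]1O[Si](C)(C)C(C)(C)C | intermediate
18 | methyl 2-[(1R,5R,7R)-7-(tert-butyldimethylsilyloxy)-2-(hydroxymethyl)-1,4,4-trimethyl-5-(triisopropylsilyloxy)cyclohept-2-en-1-yl]acetate | COC(=O)C[C@]1(C)C(CO)=CC(C)(C)[C@H](O[Si](C(C)C)(C(C)C)C(C)C)C[C@H]1O[Si](C)(C)C(C)(C)C | intermediate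
19 | methyl 2-[(1R,5R,7R)-7-(tert-butyldimethylsilyloxy)-2-[(tert-butyldimethylsilyloxy)methyl]-1,4,4-trimethyl-5-(triisopropylsilyloxy)cyclohept-2-en-1-yl]acetate | COC(=O)C[C@]1(C)C(CO[Si](C)(C)C(C)(C)C)=CC(C)(C)[C@H](O[Si](C(C)C)(C(C)C)C(C)C)C[C@H]1O[Si](C)(C)C(C)(C)C | intermediate
20 | methyl 4,4,4-trifluoro-3-oxo-2-[the (1R,5R,7R)-cycloheptenyl group of 19]butanoate (C2 epimers) | COC(=O)C(C(=O)C(F)(F)F)[C@]1(C)C(CO[Si](C)(C)C(C)(C)C)=CC(C)(C)[C@H](O[Si](C(C)C)(C(C)C)C(C)C)C[C@H]1O[Si](C)(C)C(C)(C)C | intermediate (not isolated)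
21 | methyl 2-diazo-2-[(1S,5R,7R)-7-(tert-butyldimethylsilyloxy)-2-[(tert-butyldimethylsilyloxy)methyl]-1,4,4-trimethyl-5-(triisopropylsilyloxy)cyclohept-2-en-1-yl]acetate | COC(=O)C(=[N+]=[N-])[C@]1(C)C(CO[Si](C)(C)C(C)(C)C)=CC(C)(C)[C@H](O[Si](C(C)C)(C(C)C)C(C)C)C[C@H]1O[Si](C)(C)C(C)(C)C | intermediate (key-step precursor)
22 | methyl 3-(tert-butyldimethylsilyloxy)-1-[(tert-butyldimethylsilyloxy)methyl]-2,6,6-trimethyl-5-(triisopropylsilyloxy)tricyclo[5.1.0.0(2,8)]octane-8-carboxylate (C6–C9 bridge endo) | COC(=O)[C@]12[C@]3(C)[C@@]1(CO[Si](C)(C)C(C)(C)C)[C@H]2C(C)(C)[C@H](O[Si](C(C)C)(C(C)C)C(C)C)C[C@H]3O[Si](C)(C)C(C)(C)C | intermediate (key-step product)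
23 | methyl 2-(tert-butyldimethylsilyloxy)-8-[(tert-butyldimethylsilyloxy)methyl]-1,5,5-trimethyl-4-(triisopropylsilyloxy)bicyclo[4.1.1]octane-7-carboxylate (ester and CH2OSi both on the side of the C6–C9 bridge) | COC(=O)[C@H]1[C@]2(C)[C@@H](CO[Si](C)(C)C(C)(C)C)[C@H]1C(C)(C)[C@H](O[Si](C(C)C)(C(C)C)C(C)C)C[C@H]2O[Si](C)(C)C(C)(C)C | intermediate
24 | tert-butyl{[2-(tert-butyldimethylsilyloxy)-7-(1-methoxyethenyl)-1,5,5-trimethyl-4-(triisopropylsilyloxy)bicyclo[4.1.1]octan-8-yl]methoxy}dimethylsilane (ring configuration as 23) | COC(=C)[C@H]1[C@]2(C)[C@@H](CO[Si](C)(C)C(C)(C)C)[C@H]1C(C)(C)[C@H](O[Si](C(C)C)(C(C)C)C(C)C)C[C@H]2O[Si](C)(C)C(C)(C)C | intermediate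
25 | 1-[2-(tert-butyldimethylsilyloxy)-8-[(tert-butyldimethylsilyloxy)methyl]-1,5,5-trimethyl-4-(triisopropylsilyloxy)bicyclo[4.1.1]octan-7-yl]ethan-1-one | CC(=O)[C@H]1[C@]2(C)[C@@H](CO[Si](C)(C)C(C)(C)C)[C@H]1C(C)(C)[C@H](O[Si](C(C)C)(C(C)C)C(C)C)C[C@H]2O[Si](C)(C)C(C)(C)C | intermediate (not isolated)
26 | 1-[2-(tert-butyldimethylsilyloxy)-8-(hydroxymethyl)-1,5,5-trimethyl-4-(triisopropylsilyloxy)bicyclo[4.1.1]octan-7-yl]ethan-1-one | CC(=O)[C@H]1[C@]2(C)[C@@H](CO)[C@H]1C(C)(C)[C@H](O[Si](C(C)C)(C(C)C)C(C)C)C[C@H]2O[Si](C)(C)C(C)(C)C | intermediate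
27 | 8-acetyl-2-(tert-butyldimethylsilyloxy)-1,5,5-trimethyl-4-(triisopropylsilyloxy)bicyclo[4.1.1]octane-7-carbaldehyde | CC(=O)[C@H]1[C@]2(C)[C@@H](C=O)[C@H]1C(C)(C)[C@H](O[Si](C(C)C)(C(C)C)C(C)C)C[C@H]2O[Si](C)(C)C(C)(C)C | intermediate
28 | dimethyl {2-[8-acetyl-2-(tert-butyldimethylsilyloxy)-1,5,5-trimethyl-4-(triisopropylsilyloxy)bicyclo[4.1.1]octan-7-yl]-2-oxoethyl}phosphonate | CC(=O)[C@H]1[C@]2(C)[C@@H](C(=O)CP(=O)(OC)OC)[C@H]1C(C)(C)[C@H](O[Si](C(C)C)(C(C)C)C(C)C)C[C@H]2O[Si](C)(C)C(C)(C)C | intermediate
29 | (1R,2R,3R,5R,7S,8R)-3-(tert-butyldimethylsilyloxy)-2,6,6,11-tetramethyl-5-(triisopropylsilyloxy)tricyclo[5.4.0.0(2,8)]undec-10-en-9-one | CC(C)(C)[Si](C)(C)O[C@@H]1C[C@@H](O[Si](C(C)C)(C(C)C)C(C)C)C(C)(C)[C@@H]2[C@H]3C(=O)C=C(C)[C@@H]2[C@]31C | intermediate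
30 | (1R,2R,3R,5R,7S,8R)-3-hydroxy-2,6,6,11-tetramethyl-5-(triisopropylsilyloxy)tricyclo[5.4.0.0(2,8)]undec-10-en-9-one | O[C@@H]1C[C@@H](O[Si](C(C)C)(C(C)C)C(C)C)C(C)(C)[C@@H]2[C@H]3C(=O)C=C(C)[C@@H]2[C@]31C | intermediate
31 | (1R,2R,3R,5R,7S,8R)-2,6,6,11-tetramethyl-9-oxo-5-(triisopropylsilyloxy)tricyclo[5.4.0.0(2,8)]undec-10-en-3-yl (2E)-2-methylbut-2-enoate | C/C=C(\C)C(=O)O[C@@H]1C[C@@H](O[Si](C(C)C)(C(C)C)C(C)C)C(C)(C)[C@@H]2[C@H]3C(=O)C=C(C)[C@@H]2[C@]31C | intermediate
32 | (1R,2R,3R,5R,7S,8R)-5-hydroxy-2,6,6,11-tetramethyl-9-oxotricyclo[5.4.0.0(2,8)]undec-10-en-3-yl (2E)-2-methylbut-2-enoate | C/C=C(\C)C(=O)O[C@@H]1C[C@@H](O)C(C)(C)[C@@H]2[C@H]3C(=O)C=C(C)[C@@H]2[C@]31C | intermediate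
33 | CNP0194415.1, (1R,2R,3R,5R,7S,8R)-2,6,6,11-tetramethyl-5-(3-methylbutanoyloxy)-9-oxotricyclo[5.4.0.0(2,8)]undec-10-en-3-yl (2E)-2-methylbut-2-enoate (route numbering 4R,5S,7R,9R,10R,11R) | C/C=C(\C)C(=O)O[C@@H]1C[C@@H](OC(=O)CC(C)C)C(C)(C)[C@@H]2[C@H]3C(=O)C=C(C)[C@@H]2[C@]31C | target

Total step count: 26 (15 to the key-step precursor, the key step, 10 after it).
Longest linear sequence: 26 steps, from 1 and 2 to 33; the route is fully linear.

Steps most likely to fail

1. Step 16 (key step, beyond precedent). The carbenoid may be consumed before it reaches the olefin, by 1,2-migration of the C11 vinyl carbon or the methyl group from C10, by insertion into a silyl C–H bond, by attack of the O1 ether oxygen, or by dimerisation. The strained bicyclobutane may also isomerise on the metal. The fallback is metal-free and uses known reaction types; it sets out from 21 and comes back at 22. Heating 21 in toluene at 80 °C without catalyst should bring about intramolecular 1,3-dipolar cycloaddition of the diazo group to C11=C5 (bonds C4–C11 and N–C5), giving the cyclopropane-fused 1-pyrazoline F1. Irradiation of F1 (350 nm, pentane, −20 °C) should expel N2, and the 1,3-diradical should close the C4–C5 bond to give 22.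

2. Step 17. Hydrogen may open a lateral bond of the bicyclobutane (C4–C5 or C4–C10) in place of the central bond, or go on to ring-opened products. The catalyst may also isomerise the cage to a diene before hydrogen is delivered. The fallback replaces hydrogenation by a polar/radical strain-release addition; it sets out from 22 and comes back at 23. Benzenethiol with a trace of AIBN in benzene at 60 °C should add across the central bond only: the thiyl radical attacks C11 from the rear and the ester-stabilised C4 radical takes hydrogen from the thiol. This gives the C11 phenyl sulfide F2. Raney Ni in ethanol should then replace sulfur by hydrogen, delivered to the exposed exo face of the planar C11 radical, and return 23.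

3. Step 22. Once the phosphonate is deprotonated at C2, enolisation toward C11 may become too slow, so that the isomer with both arms axial is not populated. Attack on the hindered C3 ketone may also be slower than decomposition. The fallback closes the ring on the more electrophilic aldehyde and transposes the enone afterwards; it sets out from 27 and comes back at 29. Piperidinium acetate in toluene at 80 °C should epimerise the aldehyde α-centre C11 through its enamine and condense the acetyl methyl group (which becomes C2) with the C1 aldehyde, giving the transposed enone F3 (C3 ketone, C1=C2 olefin). MeLi with CeCl3 in THF at −78 °C should add to the C3 carbonyl and bring in the C3 methyl group, giving the tertiary allylic alcohol F4. Pyridinium chlorochromate, (C5H5NH)[CrO3Cl], in CH2Cl2 should then effect the Babler–Dauben oxidative 1,3-transposition to 29.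

Further compounds
F1 | step 16 | cyclopropane-fused 1-pyrazoline from 21 (C4–C11 bond and C4–N=N–C5 bridge; silyl ethers and configuration at C7, C9, C10 as in 21) | COC(=O)[C@]1(N=N2)[C@]3(C)[C@@]1(CO[Si](C)(C)C(C)(C)C)[C@H]2C(C)(C)[C@H](O[Si](C(C)C)(C(C)C)C(C)C)C[C@H]3O[Si](C)(C)C(C)(C)C
F2 | step 17 | methyl 2-(tert-butyldimethylsilyloxy)-8-[(tert-butyldimethylsilyloxy)methyl]-1,5,5-trimethyl-8-(phenylsulfanyl)-4-(triisopropylsilyloxy)bicyclo[4.1.1]octane-7-carboxylate | COC(=O)[C@H]1[C@]2(C)[C@@](CO[Si](C)(C)C(C)(C)C)(Sc3ccccc3)[C@H]1C(C)(C)[C@H](O[Si](C(C)C)(C(C)C)C(C)C)C[C@H]2O[Si](C)(C)C(C)(C)C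
F3 | step 22 | 3-(tert-butyldimethylsilyloxy)-2,6,6-trimethyl-5-(triisopropylsilyloxy)tricyclo[5.4.0.0(2,8)]undec-9-en-11-one (ring configuration as in 29) | CC(C)(C)[Si](C)(C)O[C@@H]1C[C@@H](O[Si](C(C)C)(C(C)C)C(C)C)C(C)(C)[C@@H]2[C@H]3C=CC(=O)[C@@H]2[C@]31C
F4 | step 22 | 3-(tert-butyldimethylsilyloxy)-2,6,6,11-tetramethyl-5-(triisopropylsilyloxy)tricyclo[5.4.0.0(2,8)]undec-9-en-11-ol (either configuration at the carbinol carbon) | CC(C)(C)[Si](C)(C)O[C@@H]1C[C@@H](O[Si](C(C)C)(C(C)C)C(C)C)C(C)(C)[C@@H]2[C@H]3C=CC(C)(O)[C@@H]2[C@]31C
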